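**Strategy.** The five-membered lactone ring (O–C12–C11–C7–C6) with its exocyclic C13 is read as a carbonylated 2,3-allenol: C6–OH, C7=C11=C13 and carbon monoxide. A PdCl2/CuCl2 chlorocyclocarbonylation joins the acyclic, fully functionalised allenol, CO and chloride in one operation: C11–C12 bond formation closes the butenolide and leaves C13 as an allylic chloride. This 3-(chloromethyl)butenolide is the latent C13–C11–C7 allyl nucleophile that then closes the ten-membered ring at C7–C8 onto a tethered C8 aldehyde (CrCl2), moving the double bond to C11=C13. The allenol chain comes from two butynediol-derived (Z)-vinyl iodides.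

Key step: step 12

Numbering: germacrane numbers are used. C1–C10 form the ten-membered ring; C6 bears the lactone oxygen, C7 bears C11, C11=C13 is the methylene group, C12 the lactone carbonyl, C14 (on C10) the aldehyde carbon, C15 (on C4) the CH2OH carbon, C8 the ester. Both ring double bonds are cis within the ring (E by the priority rules).

Assumption: (S,S)-ProPhenol is taken as the ligand antipode that delivers the alkynyl group to the Si face of enal 14; should the sense be the opposite, the (R,R) ligand is used.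

Step 1
Reactants: 1 but-2-yne-1,4-diol
Product: 2 4-[(4-methoxybenzyl)oxy]but-2-yn-1-ol
Conditions: NaH, 4-methoxybenzyl chloride, Bu4NI (cat.), THF/DMF, 0 °C to rt (1 in threefold excess)
Reagents that add atoms: 4-methoxybenzyl chloride COc1ccc(CCl)cc1
Why: Williamson monoetherification of the symmetrical diol, the excess of 1 keeping bis-alkylation low.

Step 2
Reactants: 2 4-[(4-methoxybenzyl)oxy]but-2-yn-1-ol
Product: 4 (2Z)-3-iodo-4-[(4-methoxybenzyl)oxy]but-2-en-1-ol, via cyclic vinylalanate 3 (not isolated)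
Conditions: NaAlH2(OCH2CH2OMe)2, THF, 0 °C to rt; then I2, −78 to 0 °C
Reagents that add atoms: iodine II
Why: Hydroxyl-directed trans-hydroalumination of the propargylic alcohol (hydride to the carbon next to CH2OH, aluminium to the distal carbon within a five-membered alanate) and iodinolysis with retention should give the (Z)-iodide, which later fixes C9 cis to C2 on C1=C10.

Step 3
Reactants: 4 (2Z)-3-iodo-4-[(4-methoxybenzyl)oxy]but-2-en-1-ol; 5 (1,3-dioxolan-2-ylmethyl)zinc bromide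
Product: 6 (2E)-4-(1,3-dioxolan-2-yl)-3-{[(4-methoxybenzyl)oxy]methyl}but-2-en-1-ol
Conditions: Pd(PPh3)4 (cat.), THF, 50 °C (excess 5)
Reagents that add atoms: none
Why: Negishi sp2–sp3 cross-coupling with retention of alkene geometry installs C9 and C8, the latter masked as a dioxolane.

Step 4
Reactants: 6 (2E)-4-(1,3-dioxolan-2-yl)-3-{[(4-methoxybenzyl)oxy]methyl}but-2-en-1-ol
Product: 7 (2E)-4-(1,3-dioxolan-2-yl)-3-{[(4-methoxybenzyl)oxy]methyl}but-2-enal
Conditions: MnO2, CH2Cl2, rt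
Reagents that add atoms: none
Why: Chemoselective MnO2 oxidation of the primary allylic alcohol to the enal without touching acetal or ether.

Step 5
Reactants: 7 (2E)-4-(1,3-dioxolan-2-yl)-3-{[(4-methoxybenzyl)oxy]methyl}but-2-enal
Product: 8 2-[(2E)-2-{[(4-methoxybenzyl)oxy]methyl}penta-2,4-dien-1-yl]-1,3-dioxolane
Conditions: Ph3PCH3Br, KN(SiMe3)2, THF, −78 to 0 °C
Reagents that add atoms: methyltriphenylphosphonium bromide C[P+](c1ccccc1)(c1ccccc1)c1ccccc1.[Br-]
Why: Wittig methylenation of the enal should give the terminal diene whose vinyl group supplies C2 and C3.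

Step 6
Reactants: 1 but-2-yne-1,4-diol
Product: 9 4-[(tert-butyldiphenylsilyl)oxy]but-2-yn-1-ol
Conditions: NaH, t-BuPh2SiCl, THF, 0 °C to rt (1 in excess)
Reagents that add atoms: tert-butyl(chloro)diphenylsilane CC(C)(C)[Si](Cl)(c1ccccc1)c1ccccc1
Why: Monosilylation of the symmetrical diol through its monosodium alkoxide.

Step 7
Reactants: 9 4-[(tert-butyldiphenylsilyl)oxy]but-2-yn-1-ol
Product: 11 (2Z)-4-[(tert-butyldiphenylsilyl)oxy]-3-iodobut-2-en-1-ol, via cyclic vinylalanate 10 (not isolated)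
Conditions: NaAlH2(OCH2CH2OMe)2, THF, 0 °C to rt; then I2, −78 to 0 °C
Reagents that add atoms: iodine II
Why: Same directed trans-hydroalumination and iodinolysis as in step 2; the (Z)-iodide later fixes C3 cis to C6 on C4=C5.

Step 8
Reactants: 8 2-[(2E)-2-{[(4-methoxybenzyl)oxy]methyl}penta-2,4-dien-1-yl]-1,3-dioxolane; 11 (2Z)-4-[(tert-butyldiphenylsilyl)oxy]-3-iodobut-2-en-1-ol
Product: 13 (2E,6E)-3-{[(tert-butyldiphenylsilyl)oxy]methyl}-8-(1,3-dioxolan-2-yl)-7-{[(4-methoxybenzyl)oxy]methyl}octa-2,6-dien-1-ol, via B-alkyl-9-BBN 12 (not isolated)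
Conditions: 9-BBN, THF, 0 °C to rt; then 11, Pd(dppf)Cl2 (cat.), AsPh3, Cs2CO3, DMF/H2O, rt
Reagents that add atoms: none
Why: 9-BBN should add only to the monosubstituted terminal alkene of the diene with boron on C3, and the B-alkyl Suzuki–Miyaura coupling with vinyl iodide 11 forms C3–C4 with retention of its geometry.

Step 9
Reactants: 13 (2E,6E)-3-{[(tert-butyldiphenylsilyl)oxy]methyl}-8-(1,3-dioxolan-2-yl)-7-{[(4-methoxybenzyl)oxy]methyl}octa-2,6-dien-1-ol
Product: 14 (2E,6E)-3-{[(tert-butyldiphenylsilyl)oxy]methyl}-8-(1,3-dioxolan-2-yl)-7-{[(4-methoxybenzyl)oxy]methyl}octa-2,6-dienal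
Conditions: MnO2, CH2Cl2, rt
Reagents that add atoms: none
Why: MnO2 oxidation of the primary allylic alcohol to the C6 enal with retention of the C4=C5 geometry.

Step 10
Reactants: 14 (2E,6E)-3-{[(tert-butyldiphenylsilyl)oxy]methyl}-8-(1,3-dioxolan-2-yl)-7-{[(4-methoxybenzyl)oxy]methyl}octa-2,6-dienal; 15 ethynyl(trimethyl)silane
Product: 17 (3R,4E,8E)-5-{[(tert-butyldiphenylsilyl)oxy]methyl}-10-(1,3-dioxolan-2-yl)-9-{[(4-methoxybenzyl)oxy]methyl}deca-4,8-dien-1-yn-3-ol, via silylated alkynol 16 (not isolated)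
Conditions: Me2Zn, (S,S)-ProPhenol (cat.), Ph3PO (cat.), toluene, 4 °C; then K2CO3, MeOH, rt
Reagents that add atoms: none
Why: Catalytic asymmetric zinc–ProPhenol alkynylation should deliver the alkynylzinc to the Si face of the enal and set C6 (R), and methanolysis of the C–Si bond then frees the terminal alkyne.

Step 11
Reactants: 17 (3R,4E,8E)-5-{[(tert-butyldiphenylsilyl)oxy]methyl}-10-(1,3-dioxolan-2-yl)-9-{[(4-methoxybenzyl)oxy]methyl}deca-4,8-dien-1-yn-3-ol
Product: 19 (4S,5E,9E)-6-{[(tert-butyldiphenylsilyl)oxy]methyl}-11-(1,3-dioxolan-2-yl)-10-{[(4-methoxybenzyl)oxy]methyl}undeca-1,2,5,9-tetraen-4-ol, via Mannich base 18 (not isolated)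
Conditions: (CH2O)n, CuI, Cy2NH, dioxane, reflux
Reagents that add atoms: paraformaldehyde (formaldehyde) C=O
Why: Crabbé homologation: the Mannich base from alkyne, formaldehyde and Cy2NH undergoes CuI-mediated 1,5-hydride transfer and loss of imine to give the terminal allene (C13), the carbinol stereocentre not being involved (its descriptor changes to S by priority only).

Step 12
Reactants: 19 (4S,5E,9E)-6-{[(tert-butyldiphenylsilyl)oxy]methyl}-11-(1,3-dioxolan-2-yl)-10-{[(4-methoxybenzyl)oxy]methyl}undeca-1,2,5,9-tetraen-4-ol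
Product: 20 (5R)-5-[(1E,5E)-2-{[(tert-butyldiphenylsilyl)oxy]methyl}-7-(1,3-dioxolan-2-yl)-6-{[(4-methoxybenzyl)oxy]methyl}hepta-1,5-dien-1-yl]-3-(chloromethyl)furan-2(5H)-one
Conditions: PdCl2 (cat.), CuCl2, CO (1 atm), propylene oxide, THF, rt
Reagents that add atoms: carbon monoxide [C-]#[O+]; CuCl2 Cl[Cu]Cl
Why: PdCl2, the hydroxyl group of 19 and CO give an alkoxycarbonylpalladium chloride (the HCl is taken up by propylene oxide); syn insertion of the distal C11=C13 bond into its Pd–acyl bond forms the C11–C12 bond and closes the five-membered ring (5-exo with respect to C11=C13, acyl carbon to the central allene carbon), leaving an η3-allyl palladium over C13–C11–C7. Chloride transfer from CuCl2 to the unhindered terminus C13 should then give the conjugated 3-(chloromethyl)furan-2(5H)-one and zerovalent palladium, which CuCl2 reoxidises to divalent palladium. The closest known reaction type is the PdCl2/CuCl2 chlorocyclocarbonylation of 2,3-allenols to 3-(chloromethyl)-2(5H)-furanones. No stereocentre is formed, and C6 is carried through unchanged because only its O–H bond reacts. The step needs chemoselectivity for the allene over the two trisubstituted alkenes (only the allene can reach the acylpalladium through a five-membered transition state), regioselectivity for C13–Cl over C7–Cl (terminal carbon, product in conjugation) and freedom from ionisation of the doubly allylic C6–O bond (buffered, amine-free medium, which also spares the base-labile C6–H of the product).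

Step 13
Reactants: 20 (5R)-5-[(1E,5E)-2-{[(tert-butyldiphenylsilyl)oxy]methyl}-7-(1,3-dioxolan-2-yl)-6-{[(4-methoxybenzyl)oxy]methyl}hepta-1,5-dien-1-yl]-3-(chloromethyl)furan-2(5H)-one
Product: 21 (3E,7E)-7-{[(tert-butyldiphenylsilyl)oxy]methyl}-8-[(2R)-4-(chloromethyl)-5-oxo-2,5-dihydrofuran-2-yl]-3-{[(4-methoxybenzyl)oxy]methyl}octa-3,7-dienal
Conditions: I2 (cat.), acetone, 40 °C; Na2S2O3 work-up, used at once
Reagents that add atoms: none
Why: Iodine-catalysed transacetalisation to acetone unmasks the C8 aldehyde under neutral, non-protic conditions, which should keep the β,γ-double bond C10=C1 out of conjugation.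

Step 14
Reactants: 21 (3E,7E)-7-{[(tert-butyldiphenylsilyl)oxy]methyl}-8-[(2R)-4-(chloromethyl)-5-oxo-2,5-dihydrofuran-2-yl]-3-{[(4-methoxybenzyl)oxy]methyl}octa-3,7-dienal
Product: 23 (6R,7R,8S,1(10)E,4E)-15-[(tert-butyldiphenylsilyl)oxy]-8-hydroxy-14-[(4-methoxybenzyl)oxy]germacra-1(10),4,11(13)-trien-12,6-olide (8α-OH), via allylchromium dichloride 22 (not isolated)
Conditions: CrCl2, THF/DMF, rt, slow addition (high dilution); pH 7 buffer, 0 °C
Reagents that add atoms: none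
Why: Intramolecular Nozaki–Hiyama–Kishi allylation: CrCl2 converts the allylic chloride into allylchromium 22, which adds to the tethered aldehyde at C7 (SE2') through a chair transition state and moves the double bond to C11=C13; A(1,3) strain across C4=C5 holds C6–H in the alkene plane so that the bridge should reach C7 on the face anti to C5 (trans-lactone, 7R), and the ring-locked E-type allyl unit with C9 equatorial should give the 7,8-anti alcohol (8S, 8α-OH).

Step 15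
Reactants: 23 (6R,7R,8S,1(10)E,4E)-15-[(tert-butyldiphenylsilyl)oxy]-8-hydroxy-14-[(4-methoxybenzyl)oxy]germacra-1(10),4,11(13)-trien-12,6-olide; 24 (2S)-2-methylbutanoic acid
Product: 25 (6R,7R,8R,1(10)E,4E)-15-[(tert-butyldiphenylsilyl)oxy]-14-[(4-methoxybenzyl)oxy]-8-{[(2S)-2-methylbutanoyl]oxy}germacra-1(10),4,11(13)-trien-12,6-olide
Conditions: PPh3, DIAD, toluene, 0 °C to rt
Reagents that add atoms: none
Why: Mitsunobu esterification: SN2 attack of the carboxylate on the C8 alkoxyphosphonium ion inverts C8 (8α-OH to 8β-ester, S to R) and leaves the acid stereocentre untouched.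

Step 16
Reactants: 25 (6R,7R,8R,1(10)E,4E)-15-[(tert-butyldiphenylsilyl)oxy]-14-[(4-methoxybenzyl)oxy]-8-{[(2S)-2-methylbutanoyl]oxy}germacra-1(10),4,11(13)-trien-12,6-olide
Product: 26 (6R,7R,8R,1(10)E,4E)-15-[(tert-butyldiphenylsilyl)oxy]-14-hydroxy-8-{[(2S)-2-methylbutanoyl]oxy}germacra-1(10),4,11(13)-trien-12,6-olide
Conditions: DDQ, CH2Cl2/pH 7 buffer, 0 °C to rt
Reagents that add atoms: none
Why: Oxidative cleavage of the 4-methoxybenzyl ether by DDQ through the benzylic oxocarbenium ion should free the C14 alcohol selectively.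

Step 17
Reactants: 26 (6R,7R,8R,1(10)E,4E)-15-[(tert-butyldiphenylsilyl)oxy]-14-hydroxy-8-{[(2S)-2-methylbutanoyl]oxy}germacra-1(10),4,11(13)-trien-12,6-olide
Product: 27 (6R,7R,8R,1(10)E,4E)-15-[(tert-butyldiphenylsilyl)oxy]-8-{[(2S)-2-methylbutanoyl]oxy}-14-oxogermacra-1(10),4,11(13)-trien-12,6-olide
Conditions: MnO2, CH2Cl2, rt
Reagents that add atoms: none
Why: MnO2 oxidises the primary allylic C14 alcohol to the conjugated aldehyde and should leave ester, lactone and silyl ether untouched.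

Step 18
Reactants: 27 (6R,7R,8R,1(10)E,4E)-15-[(tert-butyldiphenylsilyl)oxy]-8-{[(2S)-2-methylbutanoyl]oxy}-14-oxogermacra-1(10),4,11(13)-trien-12,6-olide
Product: 28 (6R,7R,8R,1(10)E,4E)-15-hydroxy-8-{[(2S)-2-methylbutanoyl]oxy}-14-oxogermacra-1(10),4,11(13)-trien-12,6-olide (CNP0168859.6)
Conditions: HF·pyridine, pyridine/THF, 0 °C to rt
Reagents that add atoms: none
Why: Fluoride cleavage of the Si–O bond under buffered conditions should free the C15 alcohol without harming the enal, the ester or the α-methylene lactone.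

**Compound list**

1 | but-2-yne-1,4-diol | OCC#CCO | starting material
2 | 4-[(4-methoxybenzyl)oxy]but-2-yn-1-ol | OCC#CCOCc1ccc(OC)cc1 | intermediate
3 | sodium 2,2-bis(2-methoxyethoxy)-3-{[(4-methoxybenzyl)oxy]methyl}-2,5-dihydro-1,2-oxaaluminol-2-uide (cyclic vinylalanate) | [Na+].COCCO[Al-]1(OCCOC)OCC=C1COCc1ccc(OC)cc1 | intermediate
4 | (2Z)-3-iodo-4-[(4-methoxybenzyl)oxy]but-2-en-1-ol | OC/C=C(\I)COCc1ccc(OC)cc1 | intermediate
5 | (1,3-dioxolan-2-ylmethyl)zinc bromide | Br[Zn]CC1OCCO1 | starting material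
6 | (2E)-4-(1,3-dioxolan-2-yl)-3-{[(4-methoxybenzyl)oxy]methyl}but-2-en-1-ol | OC/C=C(\CC1OCCO1)COCc1ccc(OC)cc1 | intermediate
7 | (2E)-4-(1,3-dioxolan-2-yl)-3-{[(4-methoxybenzyl)oxy]methyl}but-2-enal | O=C/C=C(\CC1OCCO1)COCc1ccc(OC)cc1 | intermediate
8 | 2-[(2E)-2-{[(4-methoxybenzyl)oxy]methyl}penta-2,4-dien-1-yl]-1,3-dioxolane | C=C/C=C(\CC1OCCO1)COCc1ccc(OC)cc1 | intermediate
9 | 4-[(tert-butyldiphenylsilyl)oxy]but-2-yn-1-ol | OCC#CCO[Si](c1ccccc1)(c1ccccc1)C(C)(C)C | intermediate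
10 | sodium 3-{[(tert-butyldiphenylsilyl)oxy]methyl}-2,2-bis(2-methoxyethoxy)-2,5-dihydro-1,2-oxaaluminol-2-uide (cyclic vinylalanate) | [Na+].COCCO[Al-]1(OCCOC)OCC=C1CO[Si](c1ccccc1)(c1ccccc1)C(C)(C)C | intermediate
11 | (2Z)-4-[(tert-butyldiphenylsilyl)oxy]-3-iodobut-2-en-1-ol | OC/C=C(\I)CO[Si](c1ccccc1)(c1ccccc1)C(C)(C)C | intermediate
12 | 9-[(3E)-5-(1,3-dioxolan-2-yl)-4-{[(4-methoxybenzyl)oxy]methyl}pent-3-en-1-yl]-9-borabicyclo[3.3.1]nonane | C1CC2CCCC(C1)B2CC/C=C(\CC1OCCO1)COCc1ccc(OC)cc1 | intermediate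
13 | (2E,6E)-3-{[(tert-butyldiphenylsilyl)oxy]methyl}-8-(1,3-dioxolan-2-yl)-7-{[(4-methoxybenzyl)oxy]methyl}octa-2,6-dien-1-ol | OC/C=C(/CO[Si](c1ccccc1)(c1ccccc1)C(C)(C)C)CC/C=C(\CC1OCCO1)COCc1ccc(OC)cc1 | intermediate
14 | (2E,6E)-3-{[(tert-butyldiphenylsilyl)oxy]methyl}-8-(1,3-dioxolan-2-yl)-7-{[(4-methoxybenzyl)oxy]methyl}octa-2,6-dienal | O=C/C=C(/CO[Si](c1ccccc1)(c1ccccc1)C(C)(C)C)CC/C=C(\CC1OCCO1)COCc1ccc(OC)cc1 | intermediate
15 | ethynyl(trimethyl)silane | C#C[Si](C)(C)C | starting material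
16 | (3R,4E,8E)-5-{[(tert-butyldiphenylsilyl)oxy]methyl}-10-(1,3-dioxolan-2-yl)-9-{[(4-methoxybenzyl)oxy]methyl}-1-(trimethylsilyl)deca-4,8-dien-1-yn-3-ol | O[C@@H](C#C[Si](C)(C)C)/C=C(/CO[Si](c1ccccc1)(c1ccccc1)C(C)(C)C)CC/C=C(\CC1OCCO1)COCc1ccc(OC)cc1 | intermediate
17 | (3R,4E,8E)-5-{[(tert-butyldiphenylsilyl)oxy]methyl}-10-(1,3-dioxolan-2-yl)-9-{[(4-methoxybenzyl)oxy]methyl}deca-4,8-dien-1-yn-3-ol | O[C@@H](C#C)/C=C(/CO[Si](c1ccccc1)(c1ccccc1)C(C)(C)C)CC/C=C(\CC1OCCO1)COCc1ccc(OC)cc1 | intermediate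
18 | (4R,5E,9E)-6-{[(tert-butyldiphenylsilyl)oxy]methyl}-1-(dicyclohexylamino)-11-(1,3-dioxolan-2-yl)-10-{[(4-methoxybenzyl)oxy]methyl}undeca-5,9-dien-2-yn-4-ol (Mannich base) | O[C@@H](C#CCN(C1CCCCC1)C1CCCCC1)/C=C(/CO[Si](c1ccccc1)(c1ccccc1)C(C)(C)C)CC/C=C(\CC1OCCO1)COCc1ccc(OC)cc1 | intermediate
19 | (4S,5E,9E)-6-{[(tert-butyldiphenylsilyl)oxy]methyl}-11-(1,3-dioxolan-2-yl)-10-{[(4-methoxybenzyl)oxy]methyl}undeca-1,2,5,9-tetraen-4-ol | O[C@@H](C=C=C)/C=C(/CO[Si](c1ccccc1)(c1ccccc1)C(C)(C)C)CC/C=C(\CC1OCCO1)COCc1ccc(OC)cc1 | intermediate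
20 | (5R)-5-[(1E,5E)-2-{[(tert-butyldiphenylsilyl)oxy]methyl}-7-(1,3-dioxolan-2-yl)-6-{[(4-methoxybenzyl)oxy]methyl}hepta-1,5-dien-1-yl]-3-(chloromethyl)furan-2(5H)-one | O=C1O[C@@H](C=C1CCl)/C=C(/CO[Si](c1ccccc1)(c1ccccc1)C(C)(C)C)CC/C=C(\CC1OCCO1)COCc1ccc(OC)cc1 | intermediate
21 | (3E,7E)-7-{[(tert-butyldiphenylsilyl)oxy]methyl}-8-[(2R)-4-(chloromethyl)-5-oxo-2,5-dihydrofuran-2-yl]-3-{[(4-methoxybenzyl)oxy]methyl}octa-3,7-dienal | O=C1O[C@@H](C=C1CCl)/C=C(/CO[Si](c1ccccc1)(c1ccccc1)C(C)(C)C)CC/C=C(\CC=O)COCc1ccc(OC)cc1 | intermediate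
22 | allylchromium dichloride of 21 (CrCl2 unit on C13 in place of chlorine) | O=C1O[C@@H](C=C1C[Cr](Cl)Cl)/C=C(/CO[Si](c1ccccc1)(c1ccccc1)C(C)(C)C)CC/C=C(\CC=O)COCc1ccc(OC)cc1 | intermediate
23 | (6R,7R,8S,1(10)E,4E)-15-[(tert-butyldiphenylsilyl)oxy]-8-hydroxy-14-[(4-methoxybenzyl)oxy]germacra-1(10),4,11(13)-trien-12,6-olide (trans-fused lactone, 8α-OH) | C=C1C(=O)O[C@@H]2/C=C(/CO[Si](c3ccccc3)(c3ccccc3)C(C)(C)C)CC/C=C(/COCc3ccc(OC)cc3)C[C@H](O)[C@@H]12 | intermediate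
24 | (2S)-2-methylbutanoic acid | CC[C@H](C)C(=O)O | starting material
25 | (6R,7R,8R,1(10)E,4E)-15-[(tert-butyldiphenylsilyl)oxy]-14-[(4-methoxybenzyl)oxy]-8-{[(2S)-2-methylbutanoyl]oxy}germacra-1(10),4,11(13)-trien-12,6-olide | C=C1C(=O)O[C@@H]2/C=C(/CO[Si](c3ccccc3)(c3ccccc3)C(C)(C)C)CC/C=C(/COCc3ccc(OC)cc3)C[C@@H](OC(=O)[C@@H](C)CC)[C@@H]12 | intermediate
26 | (6R,7R,8R,1(10)E,4E)-15-[(tert-butyldiphenylsilyl)oxy]-14-hydroxy-8-{[(2S)-2-methylbutanoyl]oxy}germacra-1(10),4,11(13)-trien-12,6-olide | C=C1C(=O)O[C@@H]2/C=C(/CO[Si](c3ccccc3)(c3ccccc3)C(C)(C)C)CC/C=C(/CO)C[C@@H](OC(=O)[C@@H](C)CC)[C@@H]12 | intermediate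
27 | (6R,7R,8R,1(10)E,4E)-15-[(tert-butyldiphenylsilyl)oxy]-8-{[(2S)-2-methylbutanoyl]oxy}-14-oxogermacra-1(10),4,11(13)-trien-12,6-olide | C=C1C(=O)O[C@@H]2/C=C(/CO[Si](c3ccccc3)(c3ccccc3)C(C)(C)C)CC/C=C(/C=O)C[C@@H](OC(=O)[C@@H](C)CC)[C@@H]12 | intermediate
28 | (6R,7R,8R,1(10)E,4E)-15-hydroxy-8-{[(2S)-2-methylbutanoyl]oxy}-14-oxogermacra-1(10),4,11(13)-trien-12,6-olide (CNP0168859.6) | C=C1C(=O)O[C@@H]2/C=C(/CO)CC/C=C(/C=O)C[C@@H](OC(=O)[C@@H](C)CC)[C@@H]12 | target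

**Step count.** Total: 18 steps. Longest linear sequence: 16 steps (steps 1–5 and 8–18).

**Steps most likely to fail**

Step 14. Intermolecular coupling may outrun ring closure, or the tethered, chromium-bridged chair may deliver C8 to the face of C7 syn to C5 (cis-fused lactone). The fallback sets out from 20 and comes back at 25. The chloride of 20 is exchanged for tin (Bu3SnSnBu3, Pd(PPh3)4, THF, 60 °C) to give allylstannane F1. Transacetalisation as in step 13 gives stannyl aldehyde F2. BF3·OEt2 in CH2Cl2 at −78 °C under high dilution then closes the ring by an open, non-bridged SE2' addition of the allylstannane to the complexed aldehyde; this should place O8 syn and give 8β-alcohol F3. Acylation of F3 with (2S)-2-methylbutanoic anhydride and DMAP (retention) gives 25.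

Step 15. Oxyphosphonium formation at the hindered ring alcohol may be slow, and E2 loss of the activated oxygen toward C9 (conjugated diene) may compete with substitution. The fallback sets out from 23 and comes back at 25. The alcohol is converted into chloromethanesulfonate F4 (ClCH2SO2Cl, pyridine, 0 °C) and displaced with caesium (2S)-2-methylbutanoate (from 24 and Cs2CO3) and 18-crown-6 in toluene. This is an SN2 inversion in which activation and displacement are separate and no basic betaine is present.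

Step 12. The acid released may ionise the doubly allylic C6–O bond or cleave the dioxolane, and the 1,5-diene may divert divalent palladium from carbonylation. The fallback sets out from 14 and comes back at 20. Zinc–ProPhenol addition of tert-butyldimethyl(prop-2-yn-1-yloxy)silane to 14 gives alkynol F5. Hydroxyl-directed trans-hydroalumination with NaAlH2(OCH2CH2OMe)2 through cyclic vinylalanate F6, then iodinolysis, gives (Z)-vinyl iodide F7. Carbonylative lactonisation (Pd(PPh3)2Cl2, CO, K2CO3, THF; oxidative addition, CO insertion forming C11–C12, capture of the acylpalladium by the C6 hydroxyl) gives silyloxymethyl butenolide F8. HF·pyridine at 0 °C removes the primary tert-butyldimethylsilyl group selectively to give hydroxymethyl butenolide F9. MsCl, LiCl and 2,4,6-collidine in DMF convert F9 into 20.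

**Further compounds**

F1 | step 14 | (5R)-5-[(1E,5E)-2-{[(tert-butyldiphenylsilyl)oxy]methyl}-7-(1,3-dioxolan-2-yl)-6-{[(4-methoxybenzyl)oxy]methyl}hepta-1,5-dien-1-yl]-3-[(tributylstannyl)methyl]furan-2(5H)-one | O=C1O[C@@H](C=C1C[Sn](CCCC)(CCCC)CCCC)/C=C(/CO[Si](c1ccccc1)(c1ccccc1)C(C)(C)C)CC/C=C(\CC1OCCO1)COCc1ccc(OC)cc1
F2 | step 14 | (3E,7E)-7-{[(tert-butyldiphenylsilyl)oxy]methyl}-3-{[(4-methoxybenzyl)oxy]methyl}-8-{(2R)-5-oxo-4-[(tributylstannyl)methyl]-2,5-dihydrofuran-2-yl}octa-3,7-dienal | O=C1O[C@@H](C=C1C[Sn](CCCC)(CCCC)CCCC)/C=C(/CO[Si](c1ccccc1)(c1ccccc1)C(C)(C)C)CC/C=C(\CC=O)COCc1ccc(OC)cc1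
F3 | step 14 | (6R,7R,8R,1(10)E,4E)-15-[(tert-butyldiphenylsilyl)oxy]-8-hydroxy-14-[(4-methoxybenzyl)oxy]germacra-1(10),4,11(13)-trien-12,6-olide (8β-OH) | C=C1C(=O)O[C@@H]2/C=C(/CO[Si](c3ccccc3)(c3ccccc3)C(C)(C)C)CC/C=C(/COCc3ccc(OC)cc3)C[C@@H](O)[C@@H]12
F4 | step 15 | (6R,7S,8S,1(10)E,4E)-15-[(tert-butyldiphenylsilyl)oxy]-8-[(chloromethanesulfonyl)oxy]-14-[(4-methoxybenzyl)oxy]germacra-1(10),4,11(13)-trien-12,6-olide | C=C1C(=O)O[C@@H]2/C=C(/CO[Si](c3ccccc3)(c3ccccc3)C(C)(C)C)CC/C=C(/COCc3ccc(OC)cc3)C[C@H](OS(=O)(=O)CCl)[C@@H]12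
F5 | step 12 | (4R,5E,9E)-1-[(tert-butyldimethylsilyl)oxy]-6-{[(tert-butyldiphenylsilyl)oxy]methyl}-11-(1,3-dioxolan-2-yl)-10-{[(4-methoxybenzyl)oxy]methyl}undeca-5,9-dien-2-yn-4-ol | O[C@@H](C#CCO[Si](C)(C)C(C)(C)C)/C=C(/CO[Si](c1ccccc1)(c1ccccc1)C(C)(C)C)CC/C=C(\CC1OCCO1)COCc1ccc(OC)cc1
F6 | step 12 | sodium cyclic vinylalanate of F5 (aluminium on C11 and on the C6 oxygen, two 2-methoxyethoxy ligands) | [Na+].COCCO[Al-]1(OCCOC)O[C@@H](C=C1CO[Si](C)(C)C(C)(C)C)/C=C(/CO[Si](c1ccccc1)(c1ccccc1)C(C)(C)C)CC/C=C(\CC1OCCO1)COCc1ccc(OC)cc1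
F7 | step 12 | (2Z,4R,5E,9E)-1-[(tert-butyldimethylsilyl)oxy]-6-{[(tert-butyldiphenylsilyl)oxy]methyl}-11-(1,3-dioxolan-2-yl)-2-iodo-10-{[(4-methoxybenzyl)oxy]methyl}undeca-2,5,9-trien-4-ol | O[C@@H](/C=C(\I)CO[Si](C)(C)C(C)(C)C)/C=C(/CO[Si](c1ccccc1)(c1ccccc1)C(C)(C)C)CC/C=C(\CC1OCCO1)COCc1ccc(OC)cc1
F8 | step 12 | (5R)-3-{[(tert-butyldimethylsilyl)oxy]methyl}-5-[(1E,5E)-2-{[(tert-butyldiphenylsilyl)oxy]methyl}-7-(1,3-dioxolan-2-yl)-6-{[(4-methoxybenzyl)oxy]methyl}hepta-1,5-dien-1-yl]furan-2(5H)-one | O=C1O[C@@H](C=C1CO[Si](C)(C)C(C)(C)C)/C=C(/CO[Si](c1ccccc1)(c1ccccc1)C(C)(C)C)CC/C=C(\CC1OCCO1)COCc1ccc(OC)cc1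
F9 | step 12 | (5R)-5-[(1E,5E)-2-{[(tert-butyldiphenylsilyl)oxy]methyl}-7-(1,3-dioxolan-2-yl)-6-{[(4-methoxybenzyl)oxy]methyl}hepta-1,5-dien-1-yl]-3-(hydroxymethyl)furan-2(5H)-one | O=C1O[C@@H](C=C1CO)/C=C(/CO[Si](c1ccccc1)(c1ccccc1)C(C)(C)C)CC/C=C(\CC1OCCO1)COCc1ccc(OC)cc1
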